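Readings and results were computed on assumed constants; scatter was added.

If the blue run is read as a straight line, a short flask of substrate J, reagent L and the charged catalysts Z and Q shows X early. If it is read as a curve, X stays hidden through an induction period. Two chemists hold these two views of four flasks that differ in temperature.

in all of them: Z 0.13 mM; Q 0.20 mM
- teal: J 0.067 M; L 0.10 M; temperature −25 °C; run made earlier
- blue: J 0.15 M; L 0.10 M; temperature 10 °C; run made earlier
- grey: J 0.10 M; L 0.050 M; temperature −25 °C; run made earlier
- theta: J 0.10 M; L 0.100 M; at −20 °C until 20 min, from then on at 40 °C; time 25 min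
- beta: J 0.10 M; L 0.100 M; temperature 40 °C; time 25 min
- gamma: J 0.10 M; L 0.100 M; temperature −20 °C; time 25 min
- epsilon: J 0.10 M; L 0.100 M; temperature 10 °C; time 25 min

- teal (time / min: X / %): 50.0: 0.8; 150: 0; 240: 0; 360: 0; 600: 0; 720: 0
- blue (time / min: X / %): 8.00: 1.6; 25.0: 0; 40.0: 2.6; 60.0: 2.6; 120: 12.8
- grey (time / min: X / %): 60.0: 0.2; 120: 0.6; 180: 0; 360: 0; 720: 0.2

(each reading ± 1 percentage point)

- the numbers in the tables scatter by 1 percentage point (one standard deviation)

- the flask that comes out highest in amount of X, in percent of the J charged, or "all alike" when all lie within 1.5 percentage points (theta / beta / gamma / epsilon / all alike)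
- X at the end, in percent of the J charged, theta
- X at the end, in percent of the J charged, beta
- X at the end, in percent of the J charged, gamma
- X at the end, in percent of the J charged, epsilon

The first chemist takes a steady rate: the last blue reading, spread over its 120 min, gives epsilon 2.67 % after 25 min. The second answers that from 60.0 min to 120 min the blue readings rose by a factor of 4.92, nearer 4 than 2, so she lets X follow the square of time. Her measure is the first-point time, 33.5 min at 10 °C: the time a flask takes to show one percentage point of X, X then being one point times the square of time over first-point time. For epsilon this gives 0.556 %.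

My own reckoning extends her rule. Teal still reads 0 % at 720 min, so within the scatter its first-point time is at least that. Setting aside that teal and blue also differ in J, I put the gap down to the two temperatures, which implies an apparent activation energy of at least 51.2 kJ mol⁻¹. The first-point time is then at most 4.18 min at 40 °C and at least 441 min at −20 °C. So my rule puts beta at 35.8 % or more, theta in its 5.00 min of warmth at 1.43 % or more, and gamma at 0.00321 % or less.

The forecast takes her side, calling the blue rise “roughly quadratic in time”. It names beta and gives theta 5 % (1 % to 18 %), beta 55 % (20 % to 95 %), gamma 0 % (0 % to 0.5 %) and epsilon 0.7 % (0.1 % to 3 %). These are its estimates, whereas mine are limits.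

The flasks give theta 2.98 %, beta 52.9 %, gamma 0 % and epsilon 0.213 %, so beta stands highest.

    J + Z → Z + D (k = 9.38 M⁻¹ s⁻¹, Ea = 45.0 kJ mol⁻¹)
    L + G + D → G + X (k = 146 M⁻² s⁻¹, Ea = 39.0 kJ mol⁻¹)
    2 L → E (k = 3.67 × 10⁻⁴ M⁻¹ s⁻¹, Ea = 83.0 kJ mol⁻¹)
    Q → G (k = 0.00122 s⁻¹, Ea = 103 kJ mol⁻¹)
    (constants at 40 °C)

Epsilon falls below the square estimate and below the steady 2.67 %, while beta and theta clear their limits. The steady view keeps late beta, where X goes from 21.3 % at 12.5 min to 52.9 % at 25.0 min, a factor of 2.48. Beta stands at 52.9 % at its end because of the shrinking supply of L together with the length of the run: with L held it gives 66.7 %, and left for 250 min it gives 92.3 %. One part of the temperature effect is the conversion of Q into G: with that step not warmed, beta minus gamma falls from 53 percentage points to 0.021 points, and beta's lead over gamma would lie within the margin of 1.5 points.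

A neighbour of gamma is charged with 0.40 M of L, whereas the first-point time came from runs at 0.100 M; if X follows L, that time shrinks by the square root of the ratio of the L charges, to at least 220 min, which gives at most 0.0128 %. It gives 0 %, with 97.0 % of J left.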